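## The problem

Target 31 is a dimeric isoflavonoid built on one benzene ring (ring E, 2-methoxy-4-hydroxy). Ring E carries, on neighbouring carbons, C4 of a 3,4-diarylchroman (chroman 1, benzo ring A, 3-aryl ring B) and C3 of a 3-arylchroman (chroman 2, benzo ring D). Three contiguous positions of ring E are therefore substituted (OMe, C4 of chroman 1, C3 of chroman 2), so the second bond to ring E must be made beside a bulky neighbour. There are three stereocentres: chroman 1 is (3R,4S), the two aryl groups trans, and chroman 2 is (3R). C3 and C4 of chroman 1 are adjacent, so one can steer the other and the trans arrangement is also the more stable one. C3 of chroman 2 is insulated from them by ring E and must be set by a catalyst or reagent. Five phenols must end free while three aryl methyl ethers stay, which excludes a late Lewis-acid ether cleavage and asks for protecting groups that leave by hydrogenolysis or mild acid; the doubly benzylic C4–H of chroman 1 and the electron-rich rings tolerate neither strong acid, oxidants nor stray electrophiles. The feature that opens the plan is C3 of chroman 2: it is bound to ring E, to a methylene that carries ring D, to an oxymethylene and to hydrogen. This is the pattern left when an aryl group migrates from boron to the α-carbon of a 2-substituted alkenyl boronate while an aryl electrophile bonds to the terminal carbon, and boron is then exchanged for hydrogen.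

## Retrosynthesis

**31 ⇒ 30.** The four phenolic O–H bonds of rings A, B, D and E are traced back to benzyl ethers. Benzyl is preferred to methyl or silyl because hydrogenolysis distinguishes it cleanly from the three aryl methyl ethers and is the mildest possible last step. Compound 30 has the full skeleton and all stereocentres; the forward reaction only has to spare the chroman C–O bonds, none of which is benzylic.

**30 ⇒ 29 ⇒ 28.** The O1–C2 ether bond of chroman 2 is cut to give phenol–alcohol 29, which comes from the bis-MOM ether 28. Releasing all six hydroxyls first and closing the ring on a pentaphenol was set aside, because four other phenols would compete for the activated alcohol. With MOM on exactly the two oxygens that must react, the Mitsunobu closure meets one phenol and one primary alcohol. The carbinol carbon is not stereogenic, so the forward reaction only needs 6-exo-tet ring closure.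

**28 ⇒ 27.** The C3–H bond of the future chroman 2 is traced to a C–B bond. Tertiary boronic ester 27 has the same skeleton; the forward reaction must replace boron by hydrogen with retention and without β-elimination of the neighbouring acetal oxygen.

**27 ⇒ 16 + 19 + 24.** Two bonds at the boron-bearing carbon and its neighbour are cut: ring E–C3 and CH2–ring D. This is the key disconnection. Neighbouring cuts were weighed: alkylating a ring E arylacetic acid derivative with a ring D benzyl halide needs a stoichiometric auxiliary and a ring E acetic acid that is itself hard to reach, and arylating a preformed chroman at C3 needs a C3 metal species beside an oxygen leaving group. The chosen cut divides a C66 intermediate into aryl bromide 16 (all of chroman 1), the four-carbon boronate 19 and ring D triflate 24, each short to make. The forward reaction must let ring E migrate despite its ortho substituent, must beat direct transmetallation, and must set the new centre by catalyst control.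

**16 ⇒ 15 ⇒ 8 + 13.** The C3–C4 and O1–C2 bonds of chroman 1 are cut, which is a formal [4+2] of an ortho-quinone methide with an aldehyde enamine; the anomeric hydroxyl of lactol 15 is then removed. Hydrogenation of a 3,4-diaryl-2H-chromene would give the cis isomer, and conjugate addition of a ring E nucleophile to a 3-arylcoumarin needs a ring E organometallic that cannot be made regioselectively. The annulation creates both stereocentres in one step from benzhydrol 8 and arylacetaldehyde 13 under amine catalysis.

**8 ⇒ 4 + 6.** The bond between the carbinol carbon and ring A is cut. Iodophenol 6 is magnesiated with its hydroxyl unprotected, so the oxygen that the quinone methide needs is free from the start. The forward reaction is a Grignard addition to a 2,6-disubstituted benzaldehyde.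

**4 ⇒ 3 ⇒ 2 ⇒ 1 and 6 ⇒ 5.** The formyl–aryl bond and two O-alkyl bonds of ring E aldehyde 4 are cut back to symmetric 5-bromoresorcinol 1. Formylating a benzyl ether of 3-bromo-5-methoxyphenol was rejected because the two positions beside bromine (para to OBn or para to OMe) are nearly equivalent. Starting from 1, symmetry fixes the formylation site and the hydrogen bond to the aldehyde then tells the two hydroxyls apart. Iodophenol 6 comes from commercial 3-(benzyloxy)phenol 5 by iodination at the position activated by both oxygens.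

**13 ⇒ 12 ⇒ 11 ⇒ 10 ⇒ 9.** The aldehyde carbon and the formyl–aryl bond of the ring B unit are cut back to 2,6-dimethoxyphenol 9. After benzylation the arene formylates ortho to a terminal methoxy group, which is exactly the 3-oxy-2,4-dimethoxy pattern of ring B, and a Wittig homologation adds the missing carbon.

**19 ⇒ 18 ⇒ 17 and 24 ⇒ 23 ⇒ 21 ⇒ 20.** The C–B bond of 19 is cut to a terminal alkyne (MOM ether 18 of propargyl alcohol 17); the forward reaction must place boron on the internal carbon. The triflate oxygen of 24 is traced through phenol 23 to the formyl group of aldehyde 21, made from commercial 4-(benzyloxy)-2-hydroxybenzaldehyde 20, so the 1,2,4-trioxygenation and the distinction between the two ring D oxygens are bought rather than made.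

## Roads not taken

**Alternative 1:** ring E is built rather than bought. The cut removes the ring E bonds C1–C2 and C5–C6 (ring E numbered from the carbon that carries chroman 1). It leads to ynone A1, which has the ring A aryl ketone and C3 of a finished chroman 2 on the two alkyne ends, and to the electron-rich diene A2. Forward, the CH2 terminus of A2 attacks the alkyne carbon remote from the carbonyl, the acetal carbon bonds to the other, and loss of methanol and of the silyl group gives benzophenone A3.
- Merits: the methoxy and free hydroxyl of ring E are placed unambiguously by the cycloaddition, and chroman 2 is complete beforehand.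
- Weak points: the hard part is only postponed. A3 is a diaryl ketone flanked by two ortho substituents, and a two-carbon ring B unit must still be added to it and both stereocentres of chroman 1 created, with no nearby element of control. The propargylic stereocentre of A1 is acidic once conjugated to the ynone and may racemise during the thermal cycloaddition. Chroman 2 still needs its own asymmetric synthesis.
- Comparison: this road is better in one respect, since the oxygen pattern of ring E follows from the mechanism. The chosen plan sets against it aldehyde 4, whose regiochemistry rests on the symmetry of 1 and on hydrogen bonding, and the fact that each of its later C–C bond formations (steps 10 and 17) creates stereocentres under catalyst control. Step count after the key step would be clearly higher for this alternative.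

**Alternative 2:** both carbon substituents of ring E are installed at once by aryne insertion. The cut removes the ring E–CH2 bond (future C3 of chroman 2) and the ring E–C(=O) bond (future C4 of chroman 1). Forward, fluoride releases the 3-methoxy aryne from silyl triflate A4, the enolate of β-keto ester A5 attacks the aryne carbon remote from methoxy, and acyl transfer to the adjacent carbon gives keto ester A6.
- Merits: two C–C bonds on ring E form in one convergent step with regiochemistry dictated by the methoxy group, and no organometallic has to be made on a heavily loaded intermediate.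
- Weak points: no stereocentre is set. The acetate of A6 must be alkylated with a ring D benzyl halide enantioselectively, which means exchanging the ester for an auxiliary beside a ketone, and the hindered benzophenone must again be turned into the trans-diarylchroman. The ortho keto ester can also condense on itself under base, and A4 needs several steps.
- Comparison: for assembling the ring E core this step is at least as efficient as anything in the chosen route. The chosen plan sets against it that its two ring E bond formations (steps 5 and 17) lead directly to intermediates in which the stereocentres are already set or set in the same operation.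

**Alternative 3:** chroman 1 is reached by skeletal editing. The cut removes C3 with its ring B substituent from the pyran ring and leads to 3-arylbenzofuran A7, which already carries chroman 2, and to chlorodiazirine A8. Forward, the arylchlorocarbene from A8 cyclopropanates the furan double bond and the chlorocyclopropane opens with loss of chloride to benzopyrylium salt A9.
- Merits: ring B arrives last, and the 3,4-diarylbenzopyran skeleton appears in one step.
- Weak points: carbon-atom insertion of this kind is established for indoles and pyrroles, while the benzofuran-to-benzopyrylium variant is less developed. A8 is a very electron-rich, ortho-substituted diazirine of doubtful stability, and its carbene would meet four other electron-rich arenes and several benzylic ethers. A9 is a planar cation, so both stereocentres of chroman 1 must come from reducing a tetrasubstituted ring, and syn hydrogenation gives the cis-diaryl isomer where trans is needed.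
- Comparison: this is the most concise route to the diarylbenzopyran skeleton and is better for late variation of ring B. The chosen plan sets against it an annulation (step 10) that gives the trans-(3R,4S) arrangement directly.

Key step: step 17

Remark: the catalyst enantiomer in step 10 is assigned by analogy with the accepted stereochemical model of enamine catalysis, and step 17 calls for the ligand enantiomer that gives 27; both antipodes of each catalyst are available if the sense must be inverted.

## Route

**Step 1**
Reactants: 1 5-bromobenzene-1,3-diol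
Product: 2 2-bromo-4,6-dihydroxybenzaldehyde
Conditions: POCl3, DMF, MeCN, 0 °C → rt; then H2O, 50 °C
Reagents that add atoms: N,N-dimethylformamide CN(C)C=O; water O
Why: Vilsmeier–Haack formylation of a resorcinol; attack occurs para to one hydroxyl and ortho to the other (as with orcinol), the position between the hydroxyls being more hindered, so the symmetric diol should give one aldehyde.

**Step 2**
Reactants: 2 2-bromo-4,6-dihydroxybenzaldehyde
Product: 3 4-(benzyloxy)-2-bromo-6-hydroxybenzaldehyde
Conditions: BnBr (1.05 equiv), NaHCO3, MeCN, 80 °C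
Reagents that add atoms: benzyl bromide BrCc1ccccc1
Why: Williamson etherification under weak base; the hydroxyl ortho to the formyl group is held in a hydrogen bond, so only the more acidic para hydroxyl should be alkylated, as is usual for 2,4-dihydroxybenzaldehydes.

**Step 3**
Reactants: 3 4-(benzyloxy)-2-bromo-6-hydroxybenzaldehyde
Product: 4 4-(benzyloxy)-2-bromo-6-methoxybenzaldehyde
Conditions: MeI, K2CO3, DMF, rt
Reagents that add atoms: iodomethane CI
Why: Williamson methylation of the remaining chelated phenol with the stronger base.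

**Step 4**
Reactants: 5 3-(benzyloxy)phenol
Product: 6 5-(benzyloxy)-2-iodophenol
Conditions: I2, NaHCO3, THF/H2O, 0 °C
Reagents that add atoms: iodine II
Why: Electrophilic iodination of a phenolate; the position ortho to the hydroxyl and para to the benzyloxy group is activated by both oxygens and is the least hindered, the usual outcome for 3-alkoxyphenols.

**Step 5**
Reactants: 6 5-(benzyloxy)-2-iodophenol; 4 4-(benzyloxy)-2-bromo-6-methoxybenzaldehyde
Product: 8 rac-[4-(benzyloxy)-2-bromo-6-methoxyphenyl][4-(benzyloxy)-2-hydroxyphenyl]methanol, via dimagnesiated phenolate 7 (not isolated)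
Conditions: MeMgCl, THF, −30 °C; i-PrMgCl·LiCl, −30 → 0 °C; then 4, −30 °C → rt; pH 7 buffer
Reagents that add atoms: none
Why: Deprotonation of the phenol and iodine–magnesium exchange give the magnesiated phenolate, which adds to the aldehyde (Grignard addition); the aryl bromide of 4 does not exchange with an arylmagnesium at this temperature. The carbinol centre is racemic and is erased in step 10.

**Step 6**
Reactants: 9 2,6-dimethoxyphenol
Product: 10 2-(benzyloxy)-1,3-dimethoxybenzene
Conditions: BnBr, K2CO3, DMF, 60 °C
Reagents that add atoms: benzyl bromide BrCc1ccccc1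
Why: Williamson etherification of a hindered but acidic phenol.

**Step 7**
Reactants: 10 2-(benzyloxy)-1,3-dimethoxybenzene
Product: 11 3-(benzyloxy)-2,4-dimethoxybenzaldehyde
Conditions: POCl3, DMF, 75 °C; then aq. NaOAc
Reagents that add atoms: N,N-dimethylformamide CN(C)C=O; water O
Why: Vilsmeier–Haack formylation; as with 1,2,3-trimethoxybenzene, the twisted central alkoxy group is a poor donor and attack occurs ortho to one terminal methoxy group and para to the other.

**Step 8**
Reactants: 11 3-(benzyloxy)-2,4-dimethoxybenzaldehyde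
Product: 12 2-(benzyloxy)-1,3-dimethoxy-4-(2-methoxyethenyl)benzene (E/Z mixture)
Conditions: Ph3P(CH2OMe)Cl, KOt-Bu, THF, 0 °C → rt
Reagents that add atoms: (methoxymethyl)triphenylphosphonium chloride COC[P+](c1ccccc1)(c1ccccc1)c1ccccc1.[Cl-]
Why: Wittig methoxymethylenation as a one-carbon homologation; the alkene geometry is irrelevant.

**Step 9**
Reactants: 12 2-(benzyloxy)-1,3-dimethoxy-4-(2-methoxyethenyl)benzene
Product: 13 2-[3-(benzyloxy)-2,4-dimethoxyphenyl]acetaldehyde
Conditions: 2 M HCl, THF, 40 °C; used directly
Reagents that add atoms: water O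
Why: Acid hydrolysis of the enol ether; the arylacetaldehyde is not stored.

**Step 10**
Reactants: 8 rac-[4-(benzyloxy)-2-bromo-6-methoxyphenyl][4-(benzyloxy)-2-hydroxyphenyl]methanol; 13 2-[3-(benzyloxy)-2,4-dimethoxyphenyl]acetaldehyde
Product: 15 (3R,4S)-7-(benzyloxy)-3-[3-(benzyloxy)-2,4-dimethoxyphenyl]-4-[4-(benzyloxy)-2-bromo-6-methoxyphenyl]chroman-2-ol (both C2 epimers), via ortho-quinone methide 14 (not isolated)
Conditions: (R)-α,α-diphenylprolinol trimethylsilyl ether (20 mol%), PhCO2H (20 mol%), CH2Cl2, 0 °C → rt
Reagents that add atoms: none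
Why: Acid-promoted dehydration of the electron-rich ortho-hydroxybenzhydrol gives the quinone methide, the enamine of 13 adds to it in a Michael fashion, and hydrolysis and hemiacetalisation give the lactol (formal [4+2] annulation under enamine catalysis). The prolinol ether shields one enamine face and so sets C3 and, through the synclinal transition state known from enamine additions to nitroalkenes, C4; the trans-diaryl arrangement is also the thermodynamic one because C3 can equilibrate through the open hydroxy aldehyde.

**Step 11**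
Reactants: 15 (3R,4S)-7-(benzyloxy)-3-[3-(benzyloxy)-2,4-dimethoxyphenyl]-4-[4-(benzyloxy)-2-bromo-6-methoxyphenyl]chroman-2-ol
Product: 16 (3R,4S)-7-(benzyloxy)-3-[3-(benzyloxy)-2,4-dimethoxyphenyl]-4-[4-(benzyloxy)-2-bromo-6-methoxyphenyl]chromane
Conditions: Et3SiH, BF3·OEt2, CH2Cl2, −78 → −30 °C
Reagents that add atoms: none
Why: Ionic hydrogenation of the lactol: the Lewis acid ionises the anomeric hydroxyl and the silane reduces the cyclic oxocarbenium ion at low temperature, leaving C3, C4, the benzyl ethers and the aryl bromide untouched.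

**Step 12**
Reactants: 17 prop-2-yn-1-ol
Product: 18 3-(methoxymethoxy)prop-1-yne
Conditions: MOMCl, i-Pr2NEt, CH2Cl2, 0 °C → rt
Reagents that add atoms: chloromethyl methyl ether COCCl
Why: O-alkylation with an α-chloro ether (MOM protection).

**Step 13**
Reactants: 18 3-(methoxymethoxy)prop-1-yne
Product: 19 2-[3-(methoxymethoxy)prop-1-en-2-yl]-4,4,5,5-tetramethyl-1,3,2-dioxaborolane
Conditions: B2pin2, (SIMes)CuCl (5 mol%; SIMes = 1,3-dimesitylimidazolin-2-ylidene), NaOt-Bu (5 mol%), MeOH (2 equiv), THF, −50 → −15 °C
Reagents that add atoms: bis(pinacolato)diboron CC1(C)OB(OC1(C)C)B1OC(C)(C)C(C)(C)O1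
Why: Copper-catalysed protoboration of a terminal alkyne; with an N-aryl carbene ligand on monovalent copper, borylcupration of propargylic ethers places boron on the internal carbon and methanol protonates the alkenylcopper, giving the 1,1-disubstituted alkenyl boronate.

**Step 14**
Reactants: 20 4-(benzyloxy)-2-hydroxybenzaldehyde
Product: 21 4-(benzyloxy)-2-(methoxymethoxy)benzaldehyde
Conditions: MOMCl, i-Pr2NEt, CH2Cl2, 0 °C → rt
Reagents that add atoms: chloromethyl methyl ether COCCl
Why: MOM protection of the phenol; this oxygen becomes O1 of chroman 2 and must be freed without touching benzyl ethers.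

**Step 15**
Reactants: 21 4-(benzyloxy)-2-(methoxymethoxy)benzaldehyde
Product: 23 4-(benzyloxy)-2-(methoxymethoxy)phenol, via aryl formate 22 (not isolated)
Conditions: mCPBA, CH2Cl2, 0 °C → rt; then K2CO3, MeOH, rt
Reagents that add atoms: 3-chloroperbenzoic acid OOC(=O)c1cccc(Cl)c1
Why: Baeyer–Villiger (Dakin-type) oxidation of an electron-rich benzaldehyde: aryl migration gives the formate, which methanolysis cleaves to the phenol.

**Step 16**
Reactants: 23 4-(benzyloxy)-2-(methoxymethoxy)phenol
Product: 24 4-(benzyloxy)-2-(methoxymethoxy)phenyl trifluoromethanesulfonate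
Conditions: Tf2O, pyridine, CH2Cl2, 0 °C
Reagents that add atoms: trifluoromethanesulfonic anhydride O=S(=O)(OS(=O)(=O)C(F)(F)F)C(F)(F)F
Why: O-triflation of a phenol.

**Step 17**
Reactants: 16 (3R,4S)-7-(benzyloxy)-3-[3-(benzyloxy)-2,4-dimethoxyphenyl]-4-[4-(benzyloxy)-2-bromo-6-methoxyphenyl]chromane; 19 2-[3-(methoxymethoxy)prop-1-en-2-yl]-4,4,5,5-tetramethyl-1,3,2-dioxaborolane; 24 4-(benzyloxy)-2-(methoxymethoxy)phenyl trifluoromethanesulfonate
Product: 27 (3R,4S)-7-(benzyloxy)-4-{4-(benzyloxy)-2-[(2R)-1-[4-(benzyloxy)-2-(methoxymethoxy)phenyl]-3-(methoxymethoxy)-2-(4,4,5,5-tetramethyl-1,3,2-dioxaborolan-2-yl)propan-2-yl]-6-methoxyphenyl}-3-[3-(benzyloxy)-2,4-dimethoxyphenyl]chromane, via aryllithium 25 (not isolated), via lithium boron ate complex 26 (not isolated)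
Conditions: 16, t-BuLi (2.0 equiv), THF/Et2O, −78 °C; 19, −78 °C → rt; then Pd(OAc)2 (5 mol%), Mandyphos ligand (6 mol%; 1,1'-bis[bis(4-methoxy-3,5-dimethylphenyl)phosphino]-2,2'-bis[α-(dimethylamino)benzyl]ferrocene, the enantiomer that gives 27), 24, KOTf, THF, 60 °C
Reagents that add atoms: none
Why: Bromine–lithium exchange gives aryllithium 25, which adds to the boron of 19 to give the four-coordinate ate complex 26. Zerovalent palladium, formed from Pd(OAc)2 and the bisphosphine, adds oxidatively to triflate 24; the cationic arylpalladium species binds the alkene of 26 and induces an anti 1,2-shift of ring E from boron to the α-carbon while palladium bonds to the terminal carbon, and reductive elimination forms the CH2–ring D bond. The closest known reaction type is the palladium-catalysed enantioselective conjunctive cross-coupling of α-substituted alkenylboron ate complexes with aryl triflates to tertiary boronic esters. No ring is closed; the ring E–C3 and C4–ring D bonds of the future chroman 2 are formed. The one new stereocentre, the boron-bearing carbon, is set by the chiral bisphosphine, which decides the alkene face bound to palladium and is expected to override the remote centres of chroman 1; (R) is needed so that stereoretentive exchange of boron for hydrogen gives (3R). The step needs the metallate shift to outrun direct transmetallation of the aryl or alkenyl group, which the triflate (non-coordinating counter-ion, cationic palladium) and KOTf (removes the bromide left by the exchange) should secure. The alkylpalladium intermediate has a quaternary neighbour and the acetal oxygen is γ to palladium, so neither β-hydride nor β-alkoxide elimination is open.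

**Step 18**
Reactants: 27 the tertiary pinacol boronic ester of step 17
Product: 28 (3R,4S)-7-(benzyloxy)-4-{4-(benzyloxy)-2-[(2R)-1-[4-(benzyloxy)-2-(methoxymethoxy)phenyl]-3-(methoxymethoxy)propan-2-yl]-6-methoxyphenyl}-3-[3-(benzyloxy)-2,4-dimethoxyphenyl]chromane
Conditions: TBAF·3H2O, toluene, 45 °C
Reagents that add atoms: none
Why: Fluoride-promoted protodeboronation of a tertiary benzylic boronic ester: fluoride forms the boron ate complex and hydrogen-bonded water delivers the proton to the C–B bond from the boron side, so hydrogen replaces boron with retention and fluoride is released again on work-up. Acetal and benzyl ethers are inert to fluoride.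

**Step 19**
Reactants: 28 the bis-MOM ether of step 18
Product: 29 (2R)-2-{5-(benzyloxy)-2-[(3R,4S)-7-(benzyloxy)-3-(3-(benzyloxy)-2,4-dimethoxyphenyl)chroman-4-yl]-3-methoxyphenyl}-3-[4-(benzyloxy)-2-hydroxyphenyl]propan-1-ol
Conditions: conc. HCl (cat.), MeOH/THF, 50 °C
Reagents that add atoms: none
Why: Acid-catalysed transacetalisation to methanol removes the aryl and the alkyl MOM group as dimethoxymethane, while benzyl and methyl aryl ethers stay.

**Step 20**
Reactants: 29 the phenol–alcohol of step 19
Product: 30 (3R,4S)-7-(benzyloxy)-4-{4-(benzyloxy)-2-[(3R)-7-(benzyloxy)chroman-3-yl]-6-methoxyphenyl}-3-[3-(benzyloxy)-2,4-dimethoxyphenyl]chromane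
Conditions: PPh3, DIAD, THF (0.01 M), 0 °C → rt
Reagents that add atoms: none
Why: Intramolecular Mitsunobu etherification (6-exo-tet): the only free phenol attacks the activated primary carbinol carbon, which is not stereogenic, so C3 of chroman 2 is unaffected.

**Step 21**
Reactants: 30 the tetra-O-benzyl ether of the target
Product: 31 (3R,4S)-3-(3-hydroxy-2,4-dimethoxyphenyl)-4-{4-hydroxy-2-[(3R)-7-hydroxychroman-3-yl]-6-methoxyphenyl}chroman-7-ol (CNP0305801.1)
Conditions: H2 (1 atm), 10% Pd/C, THF/MeOH, rt
Reagents that add atoms: none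
Why: Hydrogenolysis of the four aryl benzyl ethers; aryl methyl ethers, the non-benzylic chroman C–O bonds and the three stereocentres are not touched.

## Compound list

1 | 5-bromobenzene-1,3-diol | Oc1cc(O)cc(Br)c1 | starting material
2 | 2-bromo-4,6-dihydroxybenzaldehyde | O=Cc1c(O)cc(O)cc1Br | intermediate
3 | 4-(benzyloxy)-2-bromo-6-hydroxybenzaldehyde | O=Cc1c(O)cc(OCc2ccccc2)cc1Br | intermediate
4 | 4-(benzyloxy)-2-bromo-6-methoxybenzaldehyde | COc1cc(OCc2ccccc2)cc(Br)c1C=O | intermediate
5 | 3-(benzyloxy)phenol | Oc1cccc(OCc2ccccc2)c1 | starting material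
6 | 5-(benzyloxy)-2-iodophenol | Oc1cc(OCc2ccccc2)ccc1I | intermediate
7 | chloromagnesium 5-(benzyloxy)-2-(chloromagnesio)phenolate | Cl[Mg]Oc1cc(OCc2ccccc2)ccc1[Mg]Cl | intermediate
8 | rac-[4-(benzyloxy)-2-bromo-6-methoxyphenyl][4-(benzyloxy)-2-hydroxyphenyl]methanol | OC(c1ccc(OCc2ccccc2)cc1O)c1c(Br)cc(OCc2ccccc2)cc1OC | intermediate
9 | 2,6-dimethoxyphenol | COc1cccc(OC)c1O | starting material
10 | 2-(benzyloxy)-1,3-dimethoxybenzene | COc1cccc(OC)c1OCc1ccccc1 | intermediate
11 | 3-(benzyloxy)-2,4-dimethoxybenzaldehyde | COc1ccc(C=O)c(OC)c1OCc1ccccc1 | intermediate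
12 | 2-(benzyloxy)-1,3-dimethoxy-4-(2-methoxyethenyl)benzene (E/Z mixture) | COC=Cc1ccc(OC)c(OCc2ccccc2)c1OC | intermediate
13 | 2-[3-(benzyloxy)-2,4-dimethoxyphenyl]acetaldehyde | O=CCc1ccc(OC)c(OCc2ccccc2)c1OC | intermediate
14 | 3-(benzyloxy)-6-[4-(benzyloxy)-2-bromo-6-methoxybenzylidene]cyclohexa-2,4-dien-1-one | O=C1C=C(OCc2ccccc2)C=CC1=Cc1c(Br)cc(OCc2ccccc2)cc1OC | intermediate
15 | (3R,4S)-7-(benzyloxy)-3-[3-(benzyloxy)-2,4-dimethoxyphenyl]-4-[4-(benzyloxy)-2-bromo-6-methoxyphenyl]chroman-2-ol (both C2 epimers) | COc1ccc([C@@H]2C(O)Oc3cc(OCc4ccccc4)ccc3[C@H]2c2c(OC)cc(OCc3ccccc3)cc2Br)c(OC)c1OCc1ccccc1 | intermediate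
16 | (3R,4S)-7-(benzyloxy)-3-[3-(benzyloxy)-2,4-dimethoxyphenyl]-4-[4-(benzyloxy)-2-bromo-6-methoxyphenyl]chromane | COc1ccc([C@@H]2COc3cc(OCc4ccccc4)ccc3[C@H]2c2c(OC)cc(OCc3ccccc3)cc2Br)c(OC)c1OCc1ccccc1 | intermediate
17 | prop-2-yn-1-ol | C#CCO | starting material
18 | 3-(methoxymethoxy)prop-1-yne | C#CCOCOC | intermediate
19 | 2-[3-(methoxymethoxy)prop-1-en-2-yl]-4,4,5,5-tetramethyl-1,3,2-dioxaborolane | C=C(COCOC)B1OC(C)(C)C(C)(C)O1 | intermediate
20 | 4-(benzyloxy)-2-hydroxybenzaldehyde | O=Cc1ccc(OCc2ccccc2)cc1O | starting material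
21 | 4-(benzyloxy)-2-(methoxymethoxy)benzaldehyde | COCOc1cc(OCc2ccccc2)ccc1C=O | intermediate
22 | 4-(benzyloxy)-2-(methoxymethoxy)phenyl formate | COCOc1cc(OCc2ccccc2)ccc1OC=O | intermediate
23 | 4-(benzyloxy)-2-(methoxymethoxy)phenol | COCOc1cc(OCc2ccccc2)ccc1O | intermediate
24 | 4-(benzyloxy)-2-(methoxymethoxy)phenyl trifluoromethanesulfonate | COCOc1cc(OCc2ccccc2)ccc1OS(=O)(=O)C(F)(F)F | intermediate
25 | {5-(benzyloxy)-2-[(3R,4S)-7-(benzyloxy)-3-(3-(benzyloxy)-2,4-dimethoxyphenyl)chroman-4-yl]-3-methoxyphenyl}lithium | COc1ccc([C@@H]2COc3cc(OCc4ccccc4)ccc3[C@H]2c2c(OC)cc(OCc3ccccc3)cc2[Li])c(OC)c1OCc1ccccc1 | intermediate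
26 | lithium {5-(benzyloxy)-2-[(3R,4S)-7-(benzyloxy)-3-(3-(benzyloxy)-2,4-dimethoxyphenyl)chroman-4-yl]-3-methoxyphenyl}[3-(methoxymethoxy)prop-1-en-2-yl](pinacolato)borate | [Li+].COc1ccc([C@@H]2COc3cc(OCc4ccccc4)ccc3[C@H]2c2c(OC)cc(OCc3ccccc3)cc2[B-]2(C(=C)COCOC)OC(C)(C)C(C)(C)O2)c(OC)c1OCc1ccccc1 | intermediate
27 | (3R,4S)-7-(benzyloxy)-4-{4-(benzyloxy)-2-[(2R)-1-[4-(benzyloxy)-2-(methoxymethoxy)phenyl]-3-(methoxymethoxy)-2-(4,4,5,5-tetramethyl-1,3,2-dioxaborolan-2-yl)propan-2-yl]-6-methoxyphenyl}-3-[3-(benzyloxy)-2,4-dimethoxyphenyl]chromane | COc1ccc([C@@H]2COc3cc(OCc4ccccc4)ccc3[C@H]2c2c(OC)cc(OCc3ccccc3)cc2[C@@](B2OC(C)(C)C(C)(C)O2)(Cc2ccc(OCc3ccccc3)cc2OCOC)COCOC)c(OC)c1OCc1ccccc1 | intermediate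
28 | (3R,4S)-7-(benzyloxy)-4-{4-(benzyloxy)-2-[(2R)-1-[4-(benzyloxy)-2-(methoxymethoxy)phenyl]-3-(methoxymethoxy)propan-2-yl]-6-methoxyphenyl}-3-[3-(benzyloxy)-2,4-dimethoxyphenyl]chromane | COc1ccc([C@@H]2COc3cc(OCc4ccccc4)ccc3[C@H]2c2c(OC)cc(OCc3ccccc3)cc2[C@@H](Cc2ccc(OCc3ccccc3)cc2OCOC)COCOC)c(OC)c1OCc1ccccc1 | intermediate
29 | (2R)-2-{5-(benzyloxy)-2-[(3R,4S)-7-(benzyloxy)-3-(3-(benzyloxy)-2,4-dimethoxyphenyl)chroman-4-yl]-3-methoxyphenyl}-3-[4-(benzyloxy)-2-hydroxyphenyl]propan-1-ol | COc1ccc([C@@H]2COc3cc(OCc4ccccc4)ccc3[C@H]2c2c(OC)cc(OCc3ccccc3)cc2[C@@H](Cc2ccc(OCc3ccccc3)cc2O)CO)c(OC)c1OCc1ccccc1 | intermediate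
30 | (3R,4S)-7-(benzyloxy)-4-{4-(benzyloxy)-2-[(3R)-7-(benzyloxy)chroman-3-yl]-6-methoxyphenyl}-3-[3-(benzyloxy)-2,4-dimethoxyphenyl]chromane | COc1ccc([C@@H]2COc3cc(OCc4ccccc4)ccc3[C@H]2c2c(OC)cc(OCc3ccccc3)cc2[C@@H]2COc3cc(OCc4ccccc4)ccc3C2)c(OC)c1OCc1ccccc1 | intermediate
31 | (3R,4S)-3-(3-hydroxy-2,4-dimethoxyphenyl)-4-{4-hydroxy-2-[(3R)-7-hydroxychroman-3-yl]-6-methoxyphenyl}chroman-7-ol | COc1ccc([C@@H]2COc3cc(O)ccc3[C@H]2c2c(OC)cc(O)cc2[C@@H]2COc3cc(O)ccc3C2)c(OC)c1O | target

## Step count and weakest steps

Total: 21 steps. Longest linear sequence: 11 steps (steps 6, 7, 8, 9, 10, 11, 17, 18, 19, 20, 21 from 9; the ring E branch through steps 1, 2, 3, 5 is equally long).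

**Step 17 (key step).** Ring E must migrate to a carbon that becomes fully substituted beside the bulky chroman 1, so several processes may intervene:
- slow metallate shift, letting direct transmetallation of the aryl or alkenyl group to palladium take over;
- inhibition of the cationic palladium species by residual bromide;
- proton transfer from the doubly benzylic C4–H to the neighbouring aryllithium before borate formation;
- reduced facial selectivity if the catalyst and chroman 1 are mismatched.

Fallback, from 16 and 19, returning at 28 (step 18 is then not needed): Suzuki–Miyaura coupling of 16 with 19 (Pd(OAc)2, SPhos, K3PO4, toluene/H2O) should give the 2-arylallyl ether (3R,4S)-7-(benzyloxy)-4-{4-(benzyloxy)-2-methoxy-6-[3-(methoxymethoxy)prop-1-en-2-yl]phenyl}-3-[3-(benzyloxy)-2,4-dimethoxyphenyl]chromane F1. Catalytic enantioselective anti-Markovnikov hydroboration of F1 with pinacolborane (CoCl2 complex of a chiral iminopyridine–oxazoline ligand, activated with NaBHEt3) should give the primary boronic ester with the (2R) centre, (3R,4S)-7-(benzyloxy)-4-{4-(benzyloxy)-2-methoxy-6-[(2R)-1-(methoxymethoxy)-3-(4,4,5,5-tetramethyl-1,3,2-dioxaborolan-2-yl)propan-2-yl]phenyl}-3-[3-(benzyloxy)-2,4-dimethoxyphenyl]chromane F2. A B-alkyl Suzuki–Miyaura coupling of F2 with triflate 24 (Pd(OAc)2, RuPhos, K3PO4, toluene/H2O) then gives 28.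

**Step 10.** The quinone methide carries a 2,6-disubstituted aryl group on its electrophilic carbon. Addition of the bulky enamine may be slow, so that oligomerisation of the quinone methide or reversible capture by the amine wins, and facial selectivity at C4 may be lower than with simpler aryl groups.

Fallback, from 8 and 12, returning at 16: Brønsted-acid-promoted inverse-demand hetero-Diels–Alder reaction of the quinone methide from 8 with enol ether 12 (diphenyl phosphate, CH2Cl2) should give, after acid equilibration of C3, the racemic trans acetal rac-(3R,4S)-7-(benzyloxy)-3-[3-(benzyloxy)-2,4-dimethoxyphenyl]-4-[4-(benzyloxy)-2-bromo-6-methoxyphenyl]-2-methoxychromane F3. Reduction of F3 with Et3SiH/BF3·OEt2 gives racemic 16, and preparative chromatography on a chiral stationary phase removes the (3S,4R) enantiomer, (3S,4R)-7-(benzyloxy)-3-[3-(benzyloxy)-2,4-dimethoxyphenyl]-4-[4-(benzyloxy)-2-bromo-6-methoxyphenyl]chromane F4, leaving 16.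

**Step 18.** The boron ate complex has an acetal oxygen β to boron, so 1,2-elimination may compete with protonation; a dissociative pathway could erode configuration; and the hindered boron may be slow to accept fluoride.

Fallback, from 27, returning at 29: the elimination is driven to completion on purpose (anhydrous TBAF, THF, 60 °C) to the 1,1-disubstituted alkene (3R,4S)-7-(benzyloxy)-4-{4-(benzyloxy)-2-[3-(4-(benzyloxy)-2-(methoxymethoxy)phenyl)prop-1-en-2-yl]-6-methoxyphenyl}-3-[3-(benzyloxy)-2,4-dimethoxyphenyl]chromane F5. Enantioselective copper-catalysed protoboration of F5 (B2pin2, MeOH, a chiral N-heterocyclic carbene complex of CuCl, NaOt-Bu) gives the primary boronic ester (3R,4S)-7-(benzyloxy)-4-{4-(benzyloxy)-2-[(2R)-1-[4-(benzyloxy)-2-(methoxymethoxy)phenyl]-3-(4,4,5,5-tetramethyl-1,3,2-dioxaborolan-2-yl)propan-2-yl]-6-methoxyphenyl}-3-[3-(benzyloxy)-2,4-dimethoxyphenyl]chromane F6. Oxidation of F6 with NaBO3·4H2O gives the alcohol (2R)-2-{5-(benzyloxy)-2-[(3R,4S)-7-(benzyloxy)-3-(3-(benzyloxy)-2,4-dimethoxyphenyl)chroman-4-yl]-3-methoxyphenyl}-3-[4-(benzyloxy)-2-(methoxymethoxy)phenyl]propan-1-ol F7, and the acid conditions of step 19 remove the aryl MOM group of F7 to give 29.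

**Step 11.** The oxocarbenium ion may lose the C3 proton to a 4H-chromene whose re-protonation would scramble C3; it may also be captured by one of the electron-rich rings, or BF3 may cleave a benzyl ether.

Fallback, from 15, returning at 16: NaBH4 (MeOH/THF, 0 °C) reduces the open hydroxy aldehyde form of 15 to the diol (2R,3S)-3-[4-(benzyloxy)-2-bromo-6-methoxyphenyl]-3-[4-(benzyloxy)-2-hydroxyphenyl]-2-[3-(benzyloxy)-2,4-dimethoxyphenyl]propan-1-ol F8, and Mitsunobu etherification of F8 (PPh3, DIAD, THF) closes the pyran ring to 16 without an oxocarbenium ion.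

## Further compounds

F1 | step 17 | (3R,4S)-7-(benzyloxy)-4-{4-(benzyloxy)-2-methoxy-6-[3-(methoxymethoxy)prop-1-en-2-yl]phenyl}-3-[3-(benzyloxy)-2,4-dimethoxyphenyl]chromane | COc1ccc([C@@H]2COc3cc(OCc4ccccc4)ccc3[C@H]2c2c(OC)cc(OCc3ccccc3)cc2C(=C)COCOC)c(OC)c1OCc1ccccc1
F2 | step 17 | (3R,4S)-7-(benzyloxy)-4-{4-(benzyloxy)-2-methoxy-6-[(2R)-1-(methoxymethoxy)-3-(4,4,5,5-tetramethyl-1,3,2-dioxaborolan-2-yl)propan-2-yl]phenyl}-3-[3-(benzyloxy)-2,4-dimethoxyphenyl]chromane | COc1ccc([C@@H]2COc3cc(OCc4ccccc4)ccc3[C@H]2c2c(OC)cc(OCc3ccccc3)cc2[C@@H](CB2OC(C)(C)C(C)(C)O2)COCOC)c(OC)c1OCc1ccccc1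
F3 | step 10 | rac-(3R,4S)-7-(benzyloxy)-3-[3-(benzyloxy)-2,4-dimethoxyphenyl]-4-[4-(benzyloxy)-2-bromo-6-methoxyphenyl]-2-methoxychromane (racemate, one enantiomer drawn) | COc1ccc([C@@H]2C(OC)Oc3cc(OCc4ccccc4)ccc3[C@H]2c2c(OC)cc(OCc3ccccc3)cc2Br)c(OC)c1OCc1ccccc1
F4 | step 10 | (3S,4R)-7-(benzyloxy)-3-[3-(benzyloxy)-2,4-dimethoxyphenyl]-4-[4-(benzyloxy)-2-bromo-6-methoxyphenyl]chromane | COc1ccc([C@H]2COc3cc(OCc4ccccc4)ccc3[C@@H]2c2c(OC)cc(OCc3ccccc3)cc2Br)c(OC)c1OCc1ccccc1
F5 | step 18 | (3R,4S)-7-(benzyloxy)-4-{4-(benzyloxy)-2-[3-(4-(benzyloxy)-2-(methoxymethoxy)phenyl)prop-1-en-2-yl]-6-methoxyphenyl}-3-[3-(benzyloxy)-2,4-dimethoxyphenyl]chromane | COc1ccc([C@@H]2COc3cc(OCc4ccccc4)ccc3[C@H]2c2c(OC)cc(OCc3ccccc3)cc2C(=C)Cc2ccc(OCc3ccccc3)cc2OCOC)c(OC)c1OCc1ccccc1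
F6 | step 18 | (3R,4S)-7-(benzyloxy)-4-{4-(benzyloxy)-2-[(2R)-1-[4-(benzyloxy)-2-(methoxymethoxy)phenyl]-3-(4,4,5,5-tetramethyl-1,3,2-dioxaborolan-2-yl)propan-2-yl]-6-methoxyphenyl}-3-[3-(benzyloxy)-2,4-dimethoxyphenyl]chromane | COc1ccc([C@@H]2COc3cc(OCc4ccccc4)ccc3[C@H]2c2c(OC)cc(OCc3ccccc3)cc2[C@@H](Cc2ccc(OCc3ccccc3)cc2OCOC)CB2OC(C)(C)C(C)(C)O2)c(OC)c1OCc1ccccc1
F7 | step 18 | (2R)-2-{5-(benzyloxy)-2-[(3R,4S)-7-(benzyloxy)-3-(3-(benzyloxy)-2,4-dimethoxyphenyl)chroman-4-yl]-3-methoxyphenyl}-3-[4-(benzyloxy)-2-(methoxymethoxy)phenyl]propan-1-ol | COc1ccc([C@@H]2COc3cc(OCc4ccccc4)ccc3[C@H]2c2c(OC)cc(OCc3ccccc3)cc2[C@@H](Cc2ccc(OCc3ccccc3)cc2OCOC)CO)c(OC)c1OCc1ccccc1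
F8 | step 11 | (2R,3S)-3-[4-(benzyloxy)-2-bromo-6-methoxyphenyl]-3-[4-(benzyloxy)-2-hydroxyphenyl]-2-[3-(benzyloxy)-2,4-dimethoxyphenyl]propan-1-ol | COc1ccc([C@H](CO)[C@@H](c2ccc(OCc3ccccc3)cc2O)c2c(OC)cc(OCc3ccccc3)cc2Br)c(OC)c1OCc1ccccc1
A1 | alternative 1 | 1-[2,4-bis(benzyloxy)phenyl]-3-[(3R)-7-(benzyloxy)chroman-3-yl]prop-2-yn-1-one (configuration as drawn, matching C3 of chroman 2) | O=C(C#C[C@@H]1COc2cc(OCc3ccccc3)ccc2C1)c1ccc(OCc2ccccc2)cc1OCc1ccccc1
A2 | alternative 1 | 1,1-dimethoxy-3-(trimethylsilyloxy)buta-1,3-diene | COC(OC)=CC(=C)O[Si](C)(C)C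
A3 | alternative 1 | [2,4-bis(benzyloxy)phenyl]{2-[(3R)-7-(benzyloxy)chroman-3-yl]-4-hydroxy-6-methoxyphenyl}methanone | O=C(c1c(OC)cc(O)cc1[C@@H]1COc2cc(OCc3ccccc3)ccc2C1)c1ccc(OCc2ccccc2)cc1OCc1ccccc1
A4 | alternative 2 | 5-(benzyloxy)-3-methoxy-2-(trimethylsilyl)phenyl trifluoromethanesulfonate | COc1cc(OCc2ccccc2)cc(OS(=O)(=O)C(F)(F)F)c1[Si](C)(C)C
A5 | alternative 2 | methyl 3-[2,4-bis(benzyloxy)phenyl]-3-oxopropanoate | COC(=O)CC(=O)c1ccc(OCc2ccccc2)cc1OCc1ccccc1
A6 | alternative 2 | methyl 2-[2-(2,4-bis(benzyloxy)benzoyl)-5-(benzyloxy)-3-methoxyphenyl]acetate | COC(=O)Cc1cc(OCc2ccccc2)cc(OC)c1C(=O)c1ccc(OCc2ccccc2)cc1OCc1ccccc1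
A7 | alternative 3 | 6-(benzyloxy)-3-{4-(benzyloxy)-2-[(3R)-7-(benzyloxy)chroman-3-yl]-6-methoxyphenyl}benzofuran | c1oc2cc(OCc3ccccc3)ccc2c1-c1c(OC)cc(OCc2ccccc2)cc1[C@@H]1COc2cc(OCc3ccccc3)ccc2C1
A8 | alternative 3 | 3-[3-(benzyloxy)-2,4-dimethoxyphenyl]-3-chloro-3H-diazirine | COc1ccc(C2(Cl)N=N2)c(OC)c1OCc1ccccc1
A9 | alternative 3 | 7-(benzyloxy)-3-[3-(benzyloxy)-2,4-dimethoxyphenyl]-4-{4-(benzyloxy)-2-[(3R)-7-(benzyloxy)chroman-3-yl]-6-methoxyphenyl}-1-benzopyrylium chloride | COc1ccc(-c2c[o+]c3cc(OCc4ccccc4)ccc3c2-c2c(OC)cc(OCc3ccccc3)cc2[C@@H]2COc3cc(OCc4ccccc4)ccc3C2)c(OC)c1OCc1ccccc1.[Cl-]
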